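**Plan**
Daucane numbering is used: C1 = methyl-bearing fusion carbon, C4 = isopropyl carbinol, C5 = fusion CH, then C6 to C10 round the seven-membered ring; β = face of the C1 methyl.
Retrosynthesis: remove the silyl groups and the 8α,9α-epoxide, return C7–OH to a ketone, cut the C6 ester, then cut C9–C10 and C6–C7 together, which lifts the whole C7–C8(CH3)–C9 unit out of the seven-membered ring.
Enabling feature: C7–C8–C9 is a 2-methylpropenal skeleton lying between the oxygen-bearing C6 and the neopentyl C10H2; as (E)-Bu3Sn–CH=C(CH3)–CHO it accepts a radical at C9 and, after reduction by CrCl2/Me3SiCl, is a γ-silyloxyallyl nucleophile at C7.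
Forward order: the cyclopentane (C1–C5) first, by conjugate addition to a cyclopentenone, orthoformate trapping and isopropyl addition; then the seven-membered ring in one flask by a tin-to-chromium relay (4+3) annulation onto the C10 selenide and C6 aldehyde; then C7 oxidation, esterification, reduction, epoxidation, desilylation.
Stereochemistry: C1 from a ligand-controlled copper conjugate addition; C5 and C4 relayed from C1; C6 from the bridged chromium transition state of the ring closure; C7 from Luche reduction; C8/C9 from peracid attack anti to the C1 methyl.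

Key step: step 9

Remark: all bicyclic compounds are trans-fused daucanes (1β-CH3, 5α-H, 4α-isopropyl, 8-CH3); names use α/β descriptors and the SMILES are definitive.
Remark: compounds 1, 2, 12 and 20 are taken as purchasable.

**Step 1**
Reactants: 1 3-ethoxycyclopent-2-en-1-one; 2 bis(phenylselanyl)methane
Product: 5 3-[(phenylselanyl)methyl]cyclopent-2-en-1-one, via (phenylselanyl)methyllithium 3 (not isolated), via lithium 3-ethoxy-1-[(phenylselanyl)methyl]cyclopent-2-en-1-olate 4 (not isolated)
Conditions: n-BuLi, THF, −78 °C; then 1, −78 → 0 °C; then 1 M HCl (aq), 25 °C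
Reagents that add atoms: water, O
Why: Selenium–lithium exchange on 2 should give the selenium-stabilised carbanion 3, which adds 1,2 to the vinylogous ester 1, and acid converts adduct 4 into the transposed enone 5 (Stork–Danheiser alkylation–transposition); no stereocenter is formed.

**Step 2**
Reactants: 5 3-[(phenylselanyl)methyl]cyclopent-2-en-1-one
Product: 7 (S)-trimethyl({3-methyl-3-[(phenylselanyl)methyl]cyclopent-1-en-1-yl}oxy)silane, via dimethylaluminium enolate 6 (not isolated)
Conditions: Me3Al, Cu(OTf)2 (2 mol %), chiral BINOL-derived phosphoramidite ligand (4 mol %, enantiomer chosen for β-face delivery), Et2O, −30 °C; then Me3SiOTf, Et3N, −30 → 0 °C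
Reagents that add atoms: trimethylaluminium, C[Al](C)C; trimethylsilyl trifluoromethanesulfonate, C[Si](C)(C)OS(=O)(=O)C(F)(F)F
Why: Copper-catalysed asymmetric conjugate addition of Me3Al to the β-substituted cyclopentenone should build the quaternary C1 with the chiral copper–phosphoramidite complex choosing the enone face (methyl β, S at C1), and O-silylation of aluminium enolate 6 fixes the C4=C5 enol regiochemistry.

**Step 3**
Reactants: 7 (S)-trimethyl({3-methyl-3-[(phenylselanyl)methyl]cyclopent-1-en-1-yl}oxy)silane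
Product: 8 (2S,3S)-2-(dimethoxymethyl)-3-methyl-3-[(phenylselanyl)methyl]cyclopentan-1-one
Conditions: HC(OMe)3, BF3·OEt2, CH2Cl2, −78 °C
Reagents that add atoms: trimethyl orthoformate, COC(OC)OC
Why: Mukaiyama-type addition of the regiodefined enol silane to the dimethoxycarbenium ion should bring in C6 at the acetal oxidation level, the electrophile entering C5 anti to the bulkier CH2SePh arm on C1 (C5 is α to the ketone, so equilibration also favours this trans isomer).

**Step 4**
Reactants: 8 (2S,3S)-2-(dimethoxymethyl)-3-methyl-3-[(phenylselanyl)methyl]cyclopentan-1-one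
Product: 9 (1R,2R,3S)-2-(dimethoxymethyl)-3-methyl-3-[(phenylselanyl)methyl]-1-(propan-2-yl)cyclopentan-1-ol
Conditions: i-PrMgCl, LaCl3·2LiCl, THF, 0 °C
Reagents that add atoms: isopropylmagnesium chloride, CC(C)[Mg]Cl
Why: Lanthanum-assisted Grignard 1,2-addition (little enolisation or reduction) should occur on the face of the C4 carbonyl opposite to the adjacent C5 dimethoxymethyl group, so isopropyl becomes α and the hydroxyl β.

**Step 5**
Reactants: 9 (1R,2R,3S)-2-(dimethoxymethyl)-3-methyl-3-[(phenylselanyl)methyl]-1-(propan-2-yl)cyclopentan-1-ol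
Product: 10 triethyl({(1R,2R,3S)-2-(dimethoxymethyl)-3-methyl-3-[(phenylselanyl)methyl]-1-(propan-2-yl)cyclopentyl}oxy)silane
Conditions: Et3SiOTf, 2,6-lutidine, CH2Cl2, 0 °C
Reagents that add atoms: triethylsilyl trifluoromethanesulfonate, CC[Si](CC)(CC)OS(=O)(=O)C(F)(F)F
Why: O-Silylation with the silyl triflate caps the hindered tertiary alcohol so that the later β-oxy aldehyde cannot undergo retro-aldol cleavage or dehydration; no stereocenter changes.

**Step 6**
Reactants: 10 triethyl({(1R,2R,3S)-2-(dimethoxymethyl)-3-methyl-3-[(phenylselanyl)methyl]-1-(propan-2-yl)cyclopentyl}oxy)silane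
Product: 11 (1R,2S,5R)-2-methyl-2-[(phenylselanyl)methyl]-5-(propan-2-yl)-5-[(triethylsilyl)oxy]cyclopentane-1-carbaldehyde
Conditions: PPTS (cat.), acetone/H2O, 45 °C
Reagents that add atoms: water, O
Why: Mild acid-catalysed acetal hydrolysis should free the C6 aldehyde while the tertiary silyl ether and the selenide survive, and the non-basic conditions leave the α-centre C5 untouched.

**Step 7**
Reactants: 12 (E)-3-iodo-2-methylprop-2-en-1-ol
Product: 13 (E)-2-methyl-3-(tributylstannyl)prop-2-en-1-ol
Conditions: (Bu3Sn)2, PdCl2(PPh3)2 (5 mol %), THF, 60 °C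
Reagents that add atoms: hexabutylditin, CCCC[Sn](CCCC)(CCCC)[Sn](CCCC)(CCCC)CCCC
Why: Palladium-catalysed stannylation of the vinyl iodide with the distannane (oxidative addition, tin–tin transmetallation, reductive elimination) should proceed with retention of the E geometry.

**Step 8**
Reactants: 13 (E)-2-methyl-3-(tributylstannyl)prop-2-en-1-ol
Product: 14 (E)-2-methyl-3-(tributylstannyl)prop-2-enal
Conditions: MnO2, CH2Cl2, 25 °C
Reagents that add atoms: none
Why: MnO2 allylic oxidation should give the enal without touching the vinylstannane or the alkene geometry.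

**Step 9**
Reactants: 11 (1R,2S,5R)-2-methyl-2-[(phenylselanyl)methyl]-5-(propan-2-yl)-5-[(triethylsilyl)oxy]cyclopentane-1-carbaldehyde; 14 (E)-2-methyl-3-(tributylstannyl)prop-2-enal (1.1 equiv)
Product: 18 4β-[(triethylsilyl)oxy]dauc-8-ene-6α,7α-diol, via enal aldehyde 15 (not isolated), via silyloxyallylchromium dichloride 16 (not isolated), via bis(trimethylsilyl) ether 17 (not isolated)
Conditions: AIBN (20 mol %), PhH (1 M), 80 °C; then CrCl2 (5 equiv), Me3SiCl (4 equiv), DMF, 0 → 25 °C; 1 M HCl (aq) work-up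
Reagents that add atoms: none
Why: A tin-radical chain first joins C10 to C9: Bu3Sn• (started by AIBN) abstracts the phenylselanyl group of 11, the neopentyl-type C10 radical adds to the tin-bearing C9 of 14, and the tertiary α-formyl radical at C8 expels Bu3Sn• by β-scission, which is the radical vinylation (addition–elimination) known for β-stannyl acrylates and gives enal 15. CrCl2 with Me3SiCl then reduces the silylated enal to the γ-silyloxyallylchromium 16 (divalent to trivalent chromium, metal on C9, silyloxy on C7), which adds through C7 to the C6 aldehyde and is silylated to 17; this is the chromium-mediated pinacol-type cross-coupling of enals with aldehydes, run here intramolecularly. The seven-membered ring closes by a 7-exo-trig carbonyl addition with allyl transposition (SE2′), so C8=C9 ends inside the ring with the cis geometry that ring size demands. C6 is set by the bridged six-membered transition state in which the Cr–O unit spans C9 and C6 on one face of the forming ring: the β face is capped by the C1 methyl, so the bridge lies on the α face and C6–OH becomes α, while C7–O should come out cis to it because the (E)-silyloxy group points outward (C7 is reset in steps 10 and 12, so its outcome here is immaterial). The substrate secures the selectivities needed: the allylchromium is fluxional, so the C9 configuration is irrelevant; closure through C9 to a five-membered ring is shut off because the C10 and C6 arms are trans on the cyclopentane and would have to form a trans-fused bicyclo[3.3.0]octane; divalent chromium reduces only the conjugated aldehyde, and the small excess of 14 limits intermolecular coupling.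

**Step 10**
Reactants: 18 4β-[(triethylsilyl)oxy]dauc-8-ene-6α,7α-diol
Product: 19 6α-hydroxy-4β-[(triethylsilyl)oxy]dauc-8-en-7-one
Conditions: MnO2 (activated), CH2Cl2, 25 °C
Reagents that add atoms: none
Why: Chemoselective allylic oxidation should convert only the C7 carbinol, erasing the C7 configuration and giving the conjugated α-hydroxy enone, in which C6 lies α to the ketone and keeps (or equilibrates to) the pseudo-equatorial 6α configuration.

**Step 11**
Reactants: 19 6α-hydroxy-4β-[(triethylsilyl)oxy]dauc-8-en-7-one; 20 4-[(tert-butyldimethylsilyl)oxy]benzoic acid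
Product: 21 7-oxo-4β-[(triethylsilyl)oxy]dauc-8-en-6α-yl 4-[(tert-butyldimethylsilyl)oxy]benzoate
Conditions: EDC·HCl, DMAP, CH2Cl2, 0 → 25 °C
Reagents that add atoms: none
Why: Steglich esterification should acylate the α-ketol hydroxyl at C6 with retention, the tertiary C4 oxygen being silylated and the phenol masked as its silyl ether.

**Step 12**
Reactants: 21 7-oxo-4β-[(triethylsilyl)oxy]dauc-8-en-6α-yl 4-[(tert-butyldimethylsilyl)oxy]benzoate
Product: 22 7β-hydroxy-4β-[(triethylsilyl)oxy]dauc-8-en-6α-yl 4-[(tert-butyldimethylsilyl)oxy]benzoate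
Conditions: NaBH4, CeCl3·7H2O, MeOH, −78 °C
Reagents that add atoms: none
Why: Luche 1,2-reduction should deliver hydride along the pseudo-axial α trajectory (the β approach suffers torsional strain with C6–H), giving the pseudo-equatorial 7β-alcohol trans to the C6 ester without 1,4-reduction.

**Step 13**
Reactants: 22 7β-hydroxy-4β-[(triethylsilyl)oxy]dauc-8-en-6α-yl 4-[(tert-butyldimethylsilyl)oxy]benzoate
Product: 23 4β,7β-bis[(triethylsilyl)oxy]dauc-8-en-6α-yl 4-[(tert-butyldimethylsilyl)oxy]benzoate
Conditions: Et3SiOTf, 2,6-lutidine, CH2Cl2, −78 → 0 °C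
Reagents that add atoms: triethylsilyl trifluoromethanesulfonate, CC[Si](CC)(CC)OS(=O)(=O)C(F)(F)F
Why: O-Silylation of the allylic alcohol switches off hydroxyl-directed peracid delivery and adds bulk to the β face before the epoxidation; no stereocenter changes.

**Step 14**
Reactants: 23 4β,7β-bis[(triethylsilyl)oxy]dauc-8-en-6α-yl 4-[(tert-butyldimethylsilyl)oxy]benzoate
Product: 24 8α,9α-epoxy-4β,7β-bis[(triethylsilyl)oxy]daucan-6α-yl 4-[(tert-butyldimethylsilyl)oxy]benzoate
Conditions: mCPBA, NaHCO3, CH2Cl2, 0 °C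
Reagents that add atoms: 3-chloroperoxybenzoic acid, OOC(=O)c1cccc(Cl)c1
Why: Prilezhaev epoxidation of the trisubstituted C8=C9 alkene should take place from the α face, opposite to the C1 methyl that overhangs C9 and to the 7β-silyloxy group, which sets C8 and C9 together.

**Step 15**
Reactants: 24 8α,9α-epoxy-4β,7β-bis[(triethylsilyl)oxy]daucan-6α-yl 4-[(tert-butyldimethylsilyl)oxy]benzoate
Product: 25 8α,9α-epoxy-4β,7β-dihydroxydaucan-6α-yl 4-hydroxybenzoate (CNP0290052.1)
Conditions: HF·pyridine, pyridine, THF, 0 → 25 °C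
Reagents that add atoms: none
Why: Buffered fluoride desilylation should remove both triethylsilyl ethers and the aryl silyl ether in one pass under non-basic conditions that avoid Payne rearrangement and acyl migration, giving the target.

**Compound list**
1 | 3-ethoxycyclopent-2-en-1-one | CCOC1=CC(=O)CC1 | starting material
2 | bis(phenylselanyl)methane | C([Se]c1ccccc1)[Se]c1ccccc1 | starting material
3 | (phenylselanyl)methyllithium | [Li]C[Se]c1ccccc1 | intermediate
4 | lithium 3-ethoxy-1-[(phenylselanyl)methyl]cyclopent-2-en-1-olate (racemic) | CCOC1=CC(O[Li])(C[Se]c2ccccc2)CC1 | intermediate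
5 | 3-[(phenylselanyl)methyl]cyclopent-2-en-1-one | O=C1C=C(C[Se]c2ccccc2)CC1 | intermediate
6 | dimethylaluminium (S)-3-methyl-3-[(phenylselanyl)methyl]cyclopent-1-en-1-olate | C[Al](C)OC1=C[C@@](C)(C[Se]c2ccccc2)CC1 | intermediate
7 | (S)-trimethyl({3-methyl-3-[(phenylselanyl)methyl]cyclopent-1-en-1-yl}oxy)silane | C[Si](C)(C)OC1=C[C@@](C)(C[Se]c2ccccc2)CC1 | intermediate
8 | (2S,3S)-2-(dimethoxymethyl)-3-methyl-3-[(phenylselanyl)methyl]cyclopentan-1-one | COC(OC)[C@H]1C(=O)CC[C@]1(C)C[Se]c1ccccc1 | intermediate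
9 | (1R,2R,3S)-2-(dimethoxymethyl)-3-methyl-3-[(phenylselanyl)methyl]-1-(propan-2-yl)cyclopentan-1-ol | CC(C)[C@]1(O)CC[C@](C)(C[Se]c2ccccc2)[C@H]1C(OC)OC | intermediate
10 | triethyl({(1R,2R,3S)-2-(dimethoxymethyl)-3-methyl-3-[(phenylselanyl)methyl]-1-(propan-2-yl)cyclopentyl}oxy)silane | CC(C)[C@]1(O[Si](CC)(CC)CC)CC[C@](C)(C[Se]c2ccccc2)[C@H]1C(OC)OC | intermediate
11 | (1R,2S,5R)-2-methyl-2-[(phenylselanyl)methyl]-5-(propan-2-yl)-5-[(triethylsilyl)oxy]cyclopentane-1-carbaldehyde | CC(C)[C@]1(O[Si](CC)(CC)CC)CC[C@](C)(C[Se]c2ccccc2)[C@H]1C=O | intermediate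
12 | (E)-3-iodo-2-methylprop-2-en-1-ol | OC/C(C)=C/I | starting material
13 | (E)-2-methyl-3-(tributylstannyl)prop-2-en-1-ol | OC/C(C)=C/[Sn](CCCC)(CCCC)CCCC | intermediate
14 | (E)-2-methyl-3-(tributylstannyl)prop-2-enal | O=C/C(C)=C/[Sn](CCCC)(CCCC)CCCC | intermediate
15 | 2-methyl-2-[(2E)-3-methyl-4-oxobut-2-en-1-yl]-5-(propan-2-yl)-5-[(triethylsilyl)oxy]cyclopentane-1-carbaldehyde, ring configured as in 11 | CC(C)[C@]1(O[Si](CC)(CC)CC)CC[C@](C)(C/C=C(\C)C=O)[C@H]1C=O | intermediate
16 | γ-(trimethylsilyloxy)allylchromium dichloride from 15 (CrCl2 on C9, Me3SiO on C7, fluxional) | CC(C)[C@]1(O[Si](CC)(CC)CC)CC[C@](C)(CC([Cr](Cl)Cl)C(C)=CO[Si](C)(C)C)[C@H]1C=O | intermediate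
17 | 4β-[(triethylsilyl)oxy]-6α,7α-bis[(trimethylsilyl)oxy]dauc-8-ene | CC(C)[C@]1(O[Si](CC)(CC)CC)CC[C@]2(C)CC=C(C)[C@H](O[Si](C)(C)C)[C@H](O[Si](C)(C)C)[C@H]21 | intermediate
18 | 4β-[(triethylsilyl)oxy]dauc-8-ene-6α,7α-diol | CC(C)[C@]1(O[Si](CC)(CC)CC)CC[C@]2(C)CC=C(C)[C@H](O)[C@H](O)[C@H]21 | intermediate
19 | 6α-hydroxy-4β-[(triethylsilyl)oxy]dauc-8-en-7-one | CC(C)[C@]1(O[Si](CC)(CC)CC)CC[C@]2(C)CC=C(C)C(=O)[C@H](O)[C@H]21 | intermediate
20 | 4-[(tert-butyldimethylsilyl)oxy]benzoic acid | CC(C)(C)[Si](C)(C)Oc1ccc(cc1)C(=O)O | starting material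
21 | 7-oxo-4β-[(triethylsilyl)oxy]dauc-8-en-6α-yl 4-[(tert-butyldimethylsilyl)oxy]benzoate | CC(C)[C@]1(O[Si](CC)(CC)CC)CC[C@]2(C)CC=C(C)C(=O)[C@H](OC(=O)c3ccc(O[Si](C)(C)C(C)(C)C)cc3)[C@H]21 | intermediate
22 | 7β-hydroxy-4β-[(triethylsilyl)oxy]dauc-8-en-6α-yl 4-[(tert-butyldimethylsilyl)oxy]benzoate | CC(C)[C@]1(O[Si](CC)(CC)CC)CC[C@]2(C)CC=C(C)[C@@H](O)[C@H](OC(=O)c3ccc(O[Si](C)(C)C(C)(C)C)cc3)[C@H]21 | intermediate
23 | 4β,7β-bis[(triethylsilyl)oxy]dauc-8-en-6α-yl 4-[(tert-butyldimethylsilyl)oxy]benzoate | CC(C)[C@]1(O[Si](CC)(CC)CC)CC[C@]2(C)CC=C(C)[C@@H](O[Si](CC)(CC)CC)[C@H](OC(=O)c3ccc(O[Si](C)(C)C(C)(C)C)cc3)[C@H]21 | intermediate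
24 | 8α,9α-epoxy-4β,7β-bis[(triethylsilyl)oxy]daucan-6α-yl 4-[(tert-butyldimethylsilyl)oxy]benzoate | CC(C)[C@]1(O[Si](CC)(CC)CC)CC[C@]2(C)C[C@@H]3O[C@]3(C)[C@@H](O[Si](CC)(CC)CC)[C@H](OC(=O)c3ccc(O[Si](C)(C)C(C)(C)C)cc3)[C@H]21 | intermediate
25 | 8α,9α-epoxy-4β,7β-dihydroxydaucan-6α-yl 4-hydroxybenzoate | CC(C)[C@]1(O)CC[C@]2(C)C[C@@H]3O[C@]3(C)[C@@H](O)[C@H](OC(=O)c3ccc(O)cc3)[C@H]21 | target

**Totals**
Total step count: 15. Longest linear sequence: 13 (steps 1–6 and 9–15); steps 7–8 make the three-carbon linchpin.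

**Steps most likely to fail**

Step 9. What may go wrong: 1,5-hydrogen transfer from the isopropyl C–H to the C10 radical, slow radical addition to the hindered tin-bearing carbon, intermolecular coupling of the allylchromium with a second aldehyde, or failure of the bridged ring closure. The fallback closes the ring by metathesis instead and sets the C6/C7 pair by reagent control; it sets out from 1 and comes back at 22. Allylmagnesium bromide followed by aqueous HCl would turn 1 into 3-(prop-2-en-1-yl)cyclopent-2-en-1-one F1. The conditions of steps 2 to 6 would then give in turn the enol silane trimethyl{[3-methyl-3-(prop-2-en-1-yl)cyclopent-1-en-1-yl]oxy}silane F2, the keto acetal F3, the isopropyl carbinol F4, its triethylsilyl ether F5 and the aldehyde F6. Syn-selective alkoxyallylboration of F6 with (Z)-[3-(methoxymethoxy)-2-methylallyl]diisopinocampheylborane (from the methoxymethyl ether of 2-methylprop-2-en-1-ol, s-BuLi, Ipc2BOMe and BF3·OEt2; borane enantiomer chosen for the 6α-hydroxy product) would give the 6α-hydroxy-7β-(methoxymethoxy) diene F7. Ring-closing metathesis with second-generation Grubbs catalyst would form C8=C9 and give the cycloheptene F8. Esterification with 20 (EDC·HCl, DMAP) would give the ester F9, and Me2BBr (CH2Cl2, −78 °C) would remove the methoxymethyl group to give 22.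

Step 12. What may go wrong: hydride delivery to the β face of the C7 carbonyl, or acyl migration from O6 to O7 under the borohydride conditions. The fallback reduces before esterification with intramolecular hydride delivery; it sets out from 19 and comes back at 23. Hydroxyl-directed reduction of 19 with Me4NBH(OAc)3 (MeCN/AcOH, −30 °C; Evans–Saksena reduction, hydride carried to the α face by the C6 oxygen) would give 4β-[(triethylsilyl)oxy]dauc-8-ene-6α,7β-diol F10. Selective silylation of the less hindered allylic C7 hydroxyl (Et3SiCl, imidazole, −40 °C) would give the 7β-triethylsilyl ether F11, and esterification of its C6 hydroxyl with 20 (EDC·HCl, DMAP) would give 23.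

Step 14. What may go wrong: peracid attack on the β face, so that facial selectivity is poor. The fallback replaces substrate control by reagent control: Shi epoxidation of 23 (fructose-derived ketone of the enantiomeric series matched to the α face, KHSO5, K2CO3 buffer, MeCN/H2O, 0 °C) would give 24 directly and makes no new compound.

**Further compounds**
F1 | step 9 | 3-(prop-2-en-1-yl)cyclopent-2-en-1-one | C=CCC1=CC(=O)CC1
F2 | step 9 | trimethyl{[3-methyl-3-(prop-2-en-1-yl)cyclopent-1-en-1-yl]oxy}silane, C1 configured as in 7 | C[Si](C)(C)OC1=C[C@@](C)(CC=C)CC1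
F3 | step 9 | 2-(dimethoxymethyl)-3-methyl-3-(prop-2-en-1-yl)cyclopentan-1-one, configured as 8 | COC(OC)[C@H]1C(=O)CC[C@]1(C)CC=C
F4 | step 9 | 2-(dimethoxymethyl)-3-methyl-1-(propan-2-yl)-3-(prop-2-en-1-yl)cyclopentan-1-ol, configured as 9 | CC(C)[C@]1(O)CC[C@](C)(CC=C)[C@H]1C(OC)OC
F5 | step 9 | triethylsilyl ether of F4 | CC(C)[C@]1(O[Si](CC)(CC)CC)CC[C@](C)(CC=C)[C@H]1C(OC)OC
F6 | step 9 | 2-methyl-5-(propan-2-yl)-2-(prop-2-en-1-yl)-5-[(triethylsilyl)oxy]cyclopentane-1-carbaldehyde, configured as 11 | CC(C)[C@]1(O[Si](CC)(CC)CC)CC[C@](C)(CC=C)[C@H]1C=O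
F7 | step 9 | 6α-hydroxy-7β-(methoxymethoxy) seco-diene (C6 carbinol, C7 methoxymethyl ether, C8 isopropenyl, allyl on C1) | CC(C)[C@]1(O[Si](CC)(CC)CC)CC[C@](C)(CC=C)[C@H]1[C@@H](O)[C@H](OCOC)C(C)=C
F8 | step 9 | 7β-(methoxymethoxy)-4β-[(triethylsilyl)oxy]dauc-8-en-6α-ol | CC(C)[C@]1(O[Si](CC)(CC)CC)CC[C@]2(C)CC=C(C)[C@@H](OCOC)[C@H](O)[C@H]21
F9 | step 9 | 7β-(methoxymethoxy)-4β-[(triethylsilyl)oxy]dauc-8-en-6α-yl 4-[(tert-butyldimethylsilyl)oxy]benzoate | CC(C)[C@]1(O[Si](CC)(CC)CC)CC[C@]2(C)CC=C(C)[C@@H](OCOC)[C@H](OC(=O)c3ccc(O[Si](C)(C)C(C)(C)C)cc3)[C@H]21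
F10 | step 12 | 4β-[(triethylsilyl)oxy]dauc-8-ene-6α,7β-diol | CC(C)[C@]1(O[Si](CC)(CC)CC)CC[C@]2(C)CC=C(C)[C@@H](O)[C@H](O)[C@H]21
F11 | step 12 | 4β,7β-bis[(triethylsilyl)oxy]dauc-8-en-6α-ol | CC(C)[C@]1(O[Si](CC)(CC)CC)CC[C@]2(C)CC=C(C)[C@@H](O[Si](CC)(CC)CC)[C@H](O)[C@H]21
F0 | step 14 | none | none
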